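The question is where maple, the flask followed so far to 3.00 d, stands at 10 d: how much substrate has reacted, and how handed the product and the remaining substrate are.

| setting | maple | larch | flask |
|---|---|---|---|
| left-handed substrate | 19 mM | 19 mM | 19 mM |
| right-handed substrate | 19 mM | 19 mM | 19 mM |
| partner | 2.5 equiv | 5 equiv | 2.50 equiv |
| racemization catalyst | 5 mol% | 5 mol% | 5 mol% |
| remark | the very flask that is asked about, followed so far | run made earlier |  |
| time |  |  | 10 d |

- maple (time / d: left-handed substrate / %, right-handed substrate / %): 0.208: 49.2, 49.0; 0.625: 45.3, 49.7; 1.04: 42.2, 51.4; 1.67: 39.9, 47.3; 2.50: 38.7, 48.9; 3.00: 38.4, 47.2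
- larch (time / d: left-handed substrate / %, right-handed substrate / %): 0.625: 42.4, 48.6; 0.833: 39.9, 49.2; 1.67: 33.4, 46.9; 2.50: 29.9, 47.1; 4.00: 26.0, 40.1; 8.00: 27.2, 33.3

(each reading ± 1 percentage point)

- partner is single-handed; left-handed substrate and right-handed substrate are mirror images of each other, charged as a racemate, each of them at the stated concentration
- an excess is the difference of the two amounts in percent of their sum
- an excess is below zero if the other one leads
- the handed part of partner does not stay in what it makes, so the products of the two hands are mirror images too

- part of the left-handed substrate and right-handed substrate charged together that has reacted at 10 d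
- excess of left-handed product over right-handed product in the product at 10 d
- excess of right-handed substrate over left-handed substrate among what is left of the two at 10 d

Maple and larch differ in one setting, the partner, and the substrate ratio shows what that does. Let r be c(left-handed substrate)/c(right-handed substrate). Neglecting the right-handed substrate's own reaction, a steady r means both substrates shrink at one relative rate, and the inverse of r minus r then equals D. Maple at 2.50 d reads 0.472 for this drain ratio: the left-handed substrate's lifetime against racemization over its lifetime against partner, both pseudo-first-order.

Larch at 2.50 d reads 0.940, which is 1.99 times maple's, while the partner charges stand at 2.00 to one, so within the scatter D follows c(partner). By 8.00 d, larch's D has sunk to 0.407, less than its earlier reading, although the vanished substrate amounts to 0.790 equiv against 5 equiv of partner charged. Partner therefore seems to fade on a clock of its own.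

Putting maple on that clock gives D of 0.204 at 8.00 d. At small excess the substrate excess is D divided by 4, here 5.10 %. Scaling larch's remaining substrate by the same partner ratio, as an exponent, gives 22.2 % reacted at that time, somewhat more by 10 d. This reckoning gives no figure for the product excess.

The forecast, which said of larch's stall “I read this as reversibility”, gave 31 % reacted, product excess 65 % and substrate excess 3.5 %. The flask gives 27.7 %, 91.9 % and 6.71 %.

    partner + left-handed substrate → left-handed product (k = 0.140 M⁻¹ h⁻¹)
    partner + right-handed substrate → right-handed product (k = 0.00510 M⁻¹ h⁻¹)
    left-handed substrate + racemization catalyst ⇌ right-handed substrate + racemization catalyst, rate k3*[racemization catalyst]*[left-handed substrate] forward; the back reaction follows from the equilibrium constant (k = 12.0 M⁻¹ h⁻¹)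
    partner ⇌ dormant form (K = 4.90, k = 0.00750 h⁻¹)
    2 racemization catalyst ⇌ resting dimer (K = 780 M⁻¹, k = 28.0 M⁻¹ h⁻¹)

In maple at 10 d, D as 4 times the substrate excess is 0.268, with partner at 17.5 % of its charge and dormant form at 28.7 mM. The neighbouring flask, the same recipe with 2 mol% of racemization catalyst, ends with partner at 17.8 % of its charge. Racemization catalyst stands at 55.1 % of its charge in maple and 70.5 % in the neighbouring flask, the rest being resting dimer, so this reckoning scales D by 1.95, not by the charge ratio 2.50. Reckoned so, the substrate excess comes to 13.1 %, and the neighbouring flask gives 13.0 %.

(All runs come from a simulation from invented constants; the scatter is artificial.)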